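The target is one arm of a fork: starting material leaves either with the partner as target or with the second substrate as cross product, and over-reaction product comes later out of target, so it counts to the target's arm. When I divided the two rates, the starting material and the clock dropped out and partner over second substrate stayed. So I worked with the branch ratio, the selectivity factor of this fork: target ever made over cross product.

| flask | starting material | partner | second substrate | remark | time |
|---|---|---|---|---|---|
| Saturday's | 0.54 M | 1.04 M | 0.80 M | run made earlier |  |
| Wednesday's | 1.2 M | 1.04 M | 0.80 M | run made earlier |  |
| flask | 0.80 M | 1.04 M | 0.800 M |  | 6.0 h |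

| run | time / h | target / % |
|---|---|---|
| Saturday's | 0.200 | 24 |
| Saturday's | 0.667 | 27 |
| Saturday's | 2.00 | 18 |
| Saturday's | 6.00 | 7 |
| Wednesday's | 0.200 | 23 |
| Wednesday's | 0.667 | 29 |
| Wednesday's | 2.00 | 30 |
| Wednesday's | 6.00 | 11 |

(scatter of a reading: 1.5 percentage points)

* the moment within 6.0 h at which there is most target
* the amount of target, in percent of the starting material charged, at that time

Wednesday's last two readings gave target a loss constant of 0.251 h⁻¹. Running the last readings back with it gave 31.5 % ever made on Saturday and 49.5 % on Wednesday, which are ratios of 0.460 and 0.982. The flask's starting material lies 0.394 of the way between those charges, with partner and second substrate unchanged, so I estimated for the flask a branch ratio of 0.666, or 40.0 % ever made. The target present at any moment cannot exceed the target ever made, so this figure served as my estimated ceiling for the peak, though it was an interpolation from scattered readings and not a firm bound.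

Saturday's highest reading, at 0.667 h, was 85.6 % of its amount ever made; Wednesday's, at 2.00 h, was 60.6 %. Applied to my estimated ceiling, those shares gave an estimated bracket for the flask's peak of 24.2 % to 34.2 %, and the same interpolation gave me 30.3 %. The forecast, 30 % at 0.7 h, “where formation balances decay”, stood inside that bracket.

The flask gave 30.1 % at 0.791 h.

    target → over-reaction product (k = 0.00550 min⁻¹)
    starting material + partner → target (k = 0.0470 L mol⁻¹ min⁻¹)
    starting material + second substrate → cross product (k = 0.170 L mol⁻¹ min⁻¹)
    second substrate + partner → second product (k = 0.0650 L mol⁻¹ min⁻¹)

At 6.00 h the flask held 44.2 % as target and over-reaction product against 55.8 % cross product, a branch ratio of 0.792 beside my 0.666. Scaling my ratio by the partner charge gave 1.66 for the neighbour with 2.6 M of partner. That neighbour ended with 9.80 % target and 57.5 % over-reaction product against 32.7 % cross product, a ratio of 2.06.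

The readings are calculated for substances that don't exist, and the scatter is random.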